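(The earlier runs and the new flask stem from a simulated flask for an exercise, noise included.)

In a one-step world, each molecule of starting material that leaves becomes side product or target at once, and the share of side product in the two stands at one value from the first minute. Thursday's flask is not that world, so here is the note for whoever takes over the bench.

common to all: starting material 0.36 M; coupling partner 0.468 M
- Thursday's: capture agent 0.018 M; protic impurity 7.2 mM; the very flask that is asked about, followed so far
- flask: capture agent 0.0180 M; protic impurity 7.20 mM; time 15 d

Thursday's run (percent of the starting material charged)

| time / d | side product / % | target / % | starting material / % |
|---|---|---|---|
| 0.833 | 19 | 50 | 20 |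
| 2.00 | 24 | 72 | 2 |
| 4.00 | 24 | 73 | 0 |
| 6.00 | 24 | 73 | 0 |

(readings scatter by 1.5 percentage points)

- the numbers in the tables scatter by 1.5 percentage points (one standard deviation)
- a reading or a percentage of target counts all its forms, free or not

* share of side product in side product plus target at 30 min
* share of side product in side product plus target at 15 h
* share of side product in side product plus target at 15 d
* which of side product and target there is more of at 15 d

Thursday's flask last read 73% target and 24% side product at 6.00 d, with target unchanged since 4.00 d, so leave it closed and add nothing. From those readings, side product over side product plus target comes to 24.7%; we call this the late share, the selectivity of the branch.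

Early on we treat the material in transit as a correction. Let g be the part of the consumed starting material still in transit towards a product, with material lost for good not counted in it; then the share is about the late share divided by one minus g. At 0.833 d, the readings leave 11.0% of the charge in neither product; from this we take off the 3.00% that the last reading still leaves out, which we count as lost. So g reads 10.0%, the rule gives 27.4%, and the direct reading is 27.5%, with readings scattering by 1.5 percentage points. We take the rule's figure as a first estimate for 15 h and give none for 30 min. For 15 d we commit to the late share, with target ahead.

The forecast says 85%, 31% and 24.8%, with target leading, and holds that “target arrives through an intermediate”.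

The flask gives 84.9%, 28.9% and 24.0%, with target leading. At 150 d it still holds 73.6% target and 23.3% side product. We use the late share once more at 1.50 d, where the flask holds 1.63% intermediate A and 0.901% intermediate B. Over the consumed starting material, these give g of 2.67%, so the rule gives 25.4%, against 24.7% from the simulated amounts.

    intermediate A → target (k = 0.230 h⁻¹)
    starting material → intermediate A (k = 0.0610 h⁻¹)
    intermediate A ⇌ intermediate B (K = 0.840, k = 0.150 h⁻¹)
    starting material → side product (k = 0.0190 h⁻¹)
    intermediate B → target (k = 0.170 h⁻¹)
    starting material + protic impurity → quenched substrate (k = 11.0 M⁻¹ h⁻¹)
    crystals ⇌ target, rate k7*(cs7 - [target]) while solid is left; crystals form when [target] > cs7 (solubility = 0.270 M, k = 0.990 h⁻¹)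
    capture agent + intermediate A → trapped intermediate (k = 0.280 M⁻¹ h⁻¹)

For the flask with c(starting material) at 0.61 M, the late share gives 24.7% at 15.0 d. The computed value is 24.0%, with 30.1% as crystals counted inside its 74.3% target.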